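**Strategy**

The route rests on disconnecting the lactone between its carbonyl carbon C2 and the methyl-bearing carbon C3: the (3R,5S)-3-methyloxolan-2-one ring is an isomer of the formate ester of a homoallylic alcohol. In the key step a chiral nickel–aluminium catalyst adds the formyl C–H bond across the vinyl group, closing the five-membered ring and setting C3 trans to C5 under ligand control, the former =CH2 becoming the C3 methyl. The precursor, the formate of an (S)-homoallylic alcohol, is built from geraniol. The derived allylic bromide then enters a copper-catalysed asymmetric methyl addition–enolate allylation on a quinone monoketal; face-selective reduction, ketal hydrolysis and acetylation complete the cyclohexenone.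

Key step: step 7

Assumption: the sense of induction of the chiral catalysts of steps 5 and 10 is taken by analogy with their closest precedents; where a catalyst proves to select the other face, its mirror-image ligand is used. In step 7 the ligand enantiomer that gives the drawn configuration is meant.

**Route**

Step 1
Reactants: 1 geraniol, (2E)-3,7-dimethylocta-2,6-dien-1-ol
Product: 2 tert-butyl{[(2E)-3,7-dimethylocta-2,6-dien-1-yl]oxy}dimethylsilane
Conditions: TBSCl, imidazole, CH2Cl2, 0 °C to rt
Reagents that add atoms: tert-butyldimethylsilyl chloride, CC(C)(C)[Si](C)(C)Cl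
Why: Silylation of the primary allylic alcohol should give an ether that survives the oxidation, Grignard, iridium and nickel steps and is later exchanged directly for bromide.

Step 2
Reactants: 2 tert-butyl{[(2E)-3,7-dimethylocta-2,6-dien-1-yl]oxy}dimethylsilane
Product: 3 (2E,6E)-8-[(tert-butyldimethylsilyl)oxy]-2,6-dimethylocta-2,6-dien-1-ol
Conditions: SeO2 (cat.), t-BuOOH, salicylic acid (cat.), CH2Cl2, rt
Reagents that add atoms: tert-butyl hydroperoxide, CC(C)(C)OO (terminal oxidant; its oxygen is relayed by SeO2)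
Why: Riley oxidation (ene reaction, then [2,3]-sigmatropic shift) should hydroxylate the E-methyl group of the distal, more electron-rich trisubstituted alkene and give the (E)-allylic alcohol, the proximal alkene being deactivated by its allylic silyloxy group.

Step 3
Reactants: 3 (2E,6E)-8-[(tert-butyldimethylsilyl)oxy]-2,6-dimethylocta-2,6-dien-1-ol
Product: 4 {[(2E,6E)-8-bromo-3,7-dimethylocta-2,6-dien-1-yl]oxy}(tert-butyl)dimethylsilane
Conditions: CBr4, PPh3, CH2Cl2, 0 °C
Reagents that add atoms: carbon tetrabromide, BrC(Br)(Br)Br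
Why: Appel reaction of the primary allylic alcohol should give the primary (E)-allylic bromide by SN2 displacement of the oxyphosphonium group without allylic transposition.

Step 4
Reactants: 4 {[(2E,6E)-8-bromo-3,7-dimethylocta-2,6-dien-1-yl]oxy}(tert-butyl)dimethylsilane
Product: 6 (3E,7E)-9-[(tert-butyldimethylsilyl)oxy]-3,7-dimethylnona-3,7-dien-1-ol, via alkoxysilane 5 (not isolated)
Conditions: (i-PrO)Me2SiCH2MgCl (from ClCH2SiMe2(Oi-Pr) and Mg), CuI (10 mol%), THF, −78 to 0 °C; then MeOH, KHCO3, KF, 30% H2O2, rt
Reagents that add atoms: (isopropoxydimethylsilyl)methylmagnesium chloride, CC(C)O[Si](C)(C)C[Mg]Cl; hydrogen peroxide, OO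
Why: Copper-catalysed SN2 coupling of the bulky Grignard reagent at the primary allylic carbon should keep the E-alkene, and Tamao–Fleming oxidation of the C–Si bond in the same flask should unveil the one-carbon-homologated primary alcohol.

Step 5
Reactants: 6 (3E,7E)-9-[(tert-butyldimethylsilyl)oxy]-3,7-dimethylnona-3,7-dien-1-ol
Product: 7 (4S,6E,10E)-12-[(tert-butyldimethylsilyl)oxy]-6,10-dimethyldodeca-1,6,10-trien-4-ol
Conditions: [Ir(cod)Cl]2 (2.5 mol%), (S)-Cl,MeO-BIPHEP (5 mol%), Cs2CO3 (20 mol%), 4-chloro-3-nitrobenzoic acid (10 mol%), allyl acetate, THF, 100 °C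
Reagents that add atoms: allyl acetate, C=CCOC(C)=O
Why: Iridium-catalysed transfer-hydrogenative carbonyl allylation from the alcohol oxidation level should dehydrogenate 6 to the aldehyde and allylate it at once through a closed chair transition state, the bisphosphine selecting the aldehyde face to set C4 as S, so that the labile β,γ-unsaturated aldehyde never accumulates.

Step 6
Reactants: 7 (4S,6E,10E)-12-[(tert-butyldimethylsilyl)oxy]-6,10-dimethyldodeca-1,6,10-trien-4-ol
Product: 8 (4S,6E,10E)-12-[(tert-butyldimethylsilyl)oxy]-6,10-dimethyldodeca-1,6,10-trien-4-yl formate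
Conditions: HCO2H, DCC, DMAP (cat.), CH2Cl2, 0 °C to rt
Reagents that add atoms: formic acid, O=CO
Why: Carbodiimide-mediated esterification should formylate the secondary alcohol with retention at C4, placing the future lactone carbonyl carbon on oxygen.

Step 7
Reactants: 8 (4S,6E,10E)-12-[(tert-butyldimethylsilyl)oxy]-6,10-dimethyldodeca-1,6,10-trien-4-yl formate
Product: 9 (3R,5S)-5-{(2E,6E)-8-[(tert-butyldimethylsilyl)oxy]-2,6-dimethylocta-2,6-dien-1-yl}-3-methyloxolan-2-one
Conditions: Ni(cod)2 (10 mol%), chiral diaminophosphine oxide L* [trans-1,3-bis(3,5-di-tert-butylphenyl)-4,5-diphenyl-1,3,2-diazaphospholidine 2-oxide] (10 mol%, the antipode that furnishes 3R), AlMe3 (40 mol%), PPh3 (10 mol%), toluene, 40 °C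
Reagents that add atoms: none
Why: Proposed new method: the formyl C–H bond of 8, activated by the aluminium centre held on the phosphine-oxide oxygen of the ligand, should add to zerovalent nickel with transfer of the hydride to the terminal CH2 of the tethered vinyl group, giving a six-membered (alkoxycarbonyl)(secondary alkyl) metallacycle of divalent nickel, and C–C reductive elimination then joins the carbonyl carbon to the former internal alkene carbon and returns zerovalent nickel. The closest known reaction type is the nickel/aluminium-catalysed enantioselective hydrocarbamoylation that turns homoallylic formamides into 3-methylpyrrolidin-2-ones, and ruthenium-catalysed hydroesterification shows that formate C–H bonds add across alkenes, but a nickel-catalysed, stereocontrolled lactone version is not known. The oxolan-2-one ring closes in a formal 5-exo-trig, Markovnikov hydroacylation, the 6-endo alternative (a δ-lactone) requiring a seven-membered metallacycle. The new C3 stereocenter (R) is set by the chiral ligand, which selects the alkene face in the hydride-transfer step and has to override only the weak inherent preference of the five-membered closure for the cis lactone, while C5 is untouched. The step needs chemoselectivity for the monosubstituted alkene, which the formate tether secures because only the vinyl group can reach nickel and insert while the trisubstituted alkenes are remote and hindered, and it needs C–H addition to outrun decarbonylation of the formate, which the mild temperature and the Lewis acid are meant to secure.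

Step 8
Reactants: 9 (3R,5S)-5-{(2E,6E)-8-[(tert-butyldimethylsilyl)oxy]-2,6-dimethylocta-2,6-dien-1-yl}-3-methyloxolan-2-one
Product: 10 (3R,5S)-5-[(2E,6E)-8-bromo-2,6-dimethylocta-2,6-dien-1-yl]-3-methyloxolan-2-one
Conditions: Ph3PBr2, CH2Cl2, 0 °C to rt
Reagents that add atoms: dibromotriphenylphosphorane, BrP(Br)(c1ccccc1)(c1ccccc1)c1ccccc1
Why: Dibromotriphenylphosphorane should convert the primary allylic silyl ether directly into the bromide (O-phosphonium formation, loss of the silyl bromide, SN2 attack of bromide) under base-free conditions that cannot epimerize C3 of the lactone.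

Step 9
Reactants: 11 2,3,4-trimethoxyphenol
Product: 12 2,3,4,4-tetramethoxycyclohexa-2,5-dien-1-one
Conditions: PhI(OAc)2, MeOH, 0 °C
Reagents that add atoms: methanol, CO
Why: Oxidative dearomatization of the para-methoxyphenol should give a phenoxonium ion that methanol traps at C4 as the dimethyl ketal (quinone monoketal formation).

Step 10
Reactants: 12 2,3,4,4-tetramethoxycyclohexa-2,5-dien-1-one (in excess); 10 (3R,5S)-5-[(2E,6E)-8-bromo-2,6-dimethylocta-2,6-dien-1-yl]-3-methyloxolan-2-one
Product: 14 (5R,6R)-2,3,4,4-tetramethoxy-5-methyl-6-{(2E,6E)-3,7-dimethyl-8-[(2S,4R)-4-methyl-5-oxooxolan-2-yl]octa-2,6-dien-1-yl}cyclohex-2-en-1-one, via methylzinc enolate 13 (not isolated)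
Conditions: Me2Zn, Cu(OTf)2 (3 mol%), (S,R,R)-phosphoramidite [from (S)-BINOL and bis((R)-1-phenylethyl)amine] (6 mol%), toluene, −25 °C; then 10, HMPA, THF, −25 °C to rt
Reagents that add atoms: dimethylzinc, C[Zn]C
Why: Copper/phosphoramidite-catalysed asymmetric conjugate addition of Me2Zn to the only unsubstituted enone alkene should set C5 (R) by ligand-controlled face selection, and the zinc enolate should then be C-allylated at C6 anti to the new methyl group by SN2 attack on the primary allylic bromide (tandem conjugate addition–enolate trapping), the weakly basic zinc enolate leaving the lactone and its C3 center untouched.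

Step 11
Reactants: 14 (5R,6R)-2,3,4,4-tetramethoxy-5-methyl-6-{(2E,6E)-3,7-dimethyl-8-[(2S,4R)-4-methyl-5-oxooxolan-2-yl]octa-2,6-dien-1-yl}cyclohex-2-en-1-one
Product: 15 (1R,5R,6R)-2,3,4,4-tetramethoxy-5-methyl-6-{(2E,6E)-3,7-dimethyl-8-[(2S,4R)-4-methyl-5-oxooxolan-2-yl]octa-2,6-dien-1-yl}cyclohex-2-en-1-ol
Conditions: Li[HB(s-Bu)3] (L-Selectride), THF, −78 °C
Reagents that add atoms: none
Why: The bulky hydride should add 1,2 to the ketone (the β-carbon is a fully substituted enol-ether carbon) from the face opposite the adjacent C6 side chain, giving the 1,6-cis alcohol, while the lactone is not reduced at −78 °C.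

Step 12
Reactants: 15 (1R,5R,6R)-2,3,4,4-tetramethoxy-5-methyl-6-{(2E,6E)-3,7-dimethyl-8-[(2S,4R)-4-methyl-5-oxooxolan-2-yl]octa-2,6-dien-1-yl}cyclohex-2-en-1-ol
Product: 16 (4R,5R,6R)-4-hydroxy-2,3-dimethoxy-6-methyl-5-{(2E,6E)-3,7-dimethyl-8-[(2S,4R)-4-methyl-5-oxooxolan-2-yl]octa-2,6-dien-1-yl}cyclohex-2-en-1-one
Conditions: oxalic acid, THF/H2O, rt
Reagents that add atoms: water, O
Why: Mild acid hydrolysis of the dimethyl ketal should unveil the ketone conjugated to the dimethoxy alkene (a vinylogous ester) without touching the lactone, the alkenes or the three ring stereocenters.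

Step 13
Reactants: 16 (4R,5R,6R)-4-hydroxy-2,3-dimethoxy-6-methyl-5-{(2E,6E)-3,7-dimethyl-8-[(2S,4R)-4-methyl-5-oxooxolan-2-yl]octa-2,6-dien-1-yl}cyclohex-2-en-1-one
Product: 17 CNP0600606.1, (1R,5R,6R)-2,3-dimethoxy-5-methyl-4-oxo-6-{(2E,6E)-3,7-dimethyl-8-[(2S,4R)-4-methyl-5-oxooxolan-2-yl]octa-2,6-dien-1-yl}cyclohex-2-en-1-yl acetate
Conditions: Ac2O, pyridine, DMAP (cat.), CH2Cl2, 0 °C to rt
Reagents that add atoms: acetic anhydride, CC(=O)OC(C)=O
Why: DMAP-catalysed acylation of the secondary allylic alcohol should give the acetate with retention, under conditions too mild to epimerize the ketone α-carbon or the lactone α-carbon.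

**Compound list**

1 | geraniol, (2E)-3,7-dimethylocta-2,6-dien-1-ol | OC/C=C(\C)CCC=C(C)C | starting material
2 | tert-butyl{[(2E)-3,7-dimethylocta-2,6-dien-1-yl]oxy}dimethylsilane | CC(C)(C)[Si](C)(C)OC/C=C(\C)CCC=C(C)C | intermediate
3 | (2E,6E)-8-[(tert-butyldimethylsilyl)oxy]-2,6-dimethylocta-2,6-dien-1-ol | CC(C)(C)[Si](C)(C)OC/C=C(\C)CC/C=C(\C)CO | intermediate
4 | {[(2E,6E)-8-bromo-3,7-dimethylocta-2,6-dien-1-yl]oxy}(tert-butyl)dimethylsilane | CC(C)(C)[Si](C)(C)OC/C=C(\C)CC/C=C(\C)CBr | intermediate
5 | {(3E,7E)-9-[(tert-butyldimethylsilyl)oxy]-3,7-dimethylnona-3,7-dien-1-yl}(isopropoxy)dimethylsilane | CC(C)(C)[Si](C)(C)OC/C=C(\C)CC/C=C(\C)CC[Si](C)(C)OC(C)C | intermediate (not isolated)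
6 | (3E,7E)-9-[(tert-butyldimethylsilyl)oxy]-3,7-dimethylnona-3,7-dien-1-ol | CC(C)(C)[Si](C)(C)OC/C=C(\C)CC/C=C(\C)CCO | intermediate
7 | (4S,6E,10E)-12-[(tert-butyldimethylsilyl)oxy]-6,10-dimethyldodeca-1,6,10-trien-4-ol | CC(C)(C)[Si](C)(C)OC/C=C(\C)CC/C=C(\C)C[C@@H](O)CC=C | intermediate
8 | (4S,6E,10E)-12-[(tert-butyldimethylsilyl)oxy]-6,10-dimethyldodeca-1,6,10-trien-4-yl formate | CC(C)(C)[Si](C)(C)OC/C=C(\C)CC/C=C(\C)C[C@@H](OC=O)CC=C | intermediate
9 | (3R,5S)-5-{(2E,6E)-8-[(tert-butyldimethylsilyl)oxy]-2,6-dimethylocta-2,6-dien-1-yl}-3-methyloxolan-2-one | CC(C)(C)[Si](C)(C)OC/C=C(\C)CC/C=C(\C)C[C@@H]1C[C@@H](C)C(=O)O1 | intermediate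
10 | (3R,5S)-5-[(2E,6E)-8-bromo-2,6-dimethylocta-2,6-dien-1-yl]-3-methyloxolan-2-one | BrC/C=C(\C)CC/C=C(\C)C[C@@H]1C[C@@H](C)C(=O)O1 | intermediate
11 | 2,3,4-trimethoxyphenol | COc1ccc(O)c(OC)c1OC | starting material
12 | 2,3,4,4-tetramethoxycyclohexa-2,5-dien-1-one | COC1=C(OC)C(=O)C=CC1(OC)OC | intermediate
13 | methylzinc dienolate of (5R)-2,3,4,4-tetramethoxy-5-methylcyclohex-2-en-1-one (O–ZnCH3 on C1, C1=C6 double bond) | COC1=C(OC)C(O[Zn]C)=C[C@@H](C)C1(OC)OC | intermediate (not isolated)
14 | (5R,6R)-2,3,4,4-tetramethoxy-5-methyl-6-{(2E,6E)-3,7-dimethyl-8-[(2S,4R)-4-methyl-5-oxooxolan-2-yl]octa-2,6-dien-1-yl}cyclohex-2-en-1-one | COC1=C(OC)C(=O)[C@H](C/C=C(\C)CC/C=C(\C)C[C@@H]2C[C@@H](C)C(=O)O2)[C@@H](C)C1(OC)OC | intermediate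
15 | (1R,5R,6R)-2,3,4,4-tetramethoxy-5-methyl-6-{(2E,6E)-3,7-dimethyl-8-[(2S,4R)-4-methyl-5-oxooxolan-2-yl]octa-2,6-dien-1-yl}cyclohex-2-en-1-ol | COC1=C(OC)[C@H](O)[C@H](C/C=C(\C)CC/C=C(\C)C[C@@H]2C[C@@H](C)C(=O)O2)[C@@H](C)C1(OC)OC | intermediate
16 | (4R,5R,6R)-4-hydroxy-2,3-dimethoxy-6-methyl-5-{(2E,6E)-3,7-dimethyl-8-[(2S,4R)-4-methyl-5-oxooxolan-2-yl]octa-2,6-dien-1-yl}cyclohex-2-en-1-one | COC1=C(OC)[C@H](O)[C@H](C/C=C(\C)CC/C=C(\C)C[C@@H]2C[C@@H](C)C(=O)O2)[C@@H](C)C1=O | intermediate
17 | CNP0600606.1, (1R,5R,6R)-2,3-dimethoxy-5-methyl-4-oxo-6-{(2E,6E)-3,7-dimethyl-8-[(2S,4R)-4-methyl-5-oxooxolan-2-yl]octa-2,6-dien-1-yl}cyclohex-2-en-1-yl acetate | COC1=C(OC)[C@H](OC(C)=O)[C@H](C/C=C(\C)CC/C=C(\C)C[C@@H]2C[C@@H](C)C(=O)O2)[C@@H](C)C1=O | target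

**Step count and risks**

Total step count: 13. Longest linear sequence: 12 steps (steps 1 to 8 and 10 to 13, from geraniol); step 9 is the one-step side branch.

Steps most likely to fail:

1. Step 7 (proposed new method). The formate may lose carbon monoxide at nickel, which returns alcohol 7 and poisons the catalyst. AlMe3 may attack the formate. Ligand control over the alkene face may be incomplete, so that the cis lactone forms alongside. Fallback by known chemistry, leaving the route at alcohol 7: 9-BBN hydroborates only the monosubstituted alkene and NaOH/H2O2 should give (4S,6E,10E)-12-[(tert-butyldimethylsilyl)oxy]-6,10-dimethyldodeca-6,10-diene-1,4-diol F1. TEMPO/PhI(OAc)2 should oxidise the primary alcohol and the resulting lactol to (5S)-5-{(2E,6E)-8-[(tert-butyldimethylsilyl)oxy]-2,6-dimethylocta-2,6-dien-1-yl}oxolan-2-one F2. LDA and then MeI in THF at −78 °C should methylate the lactone enolate anti to the C5 substituent, the known trans-selective alkylation, which returns to the route at lactone 9. This fallback closes the ring through oxygen and forms the C3–CH3 bond last.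

2. Step 10. C-allylation of the hindered methylzinc enolate may be slow, leftover methylzinc species may transfer methyl to the allylic bromide under copper catalysis, and the precious bromide 10 may be consumed unproductively. Fallback, leaving the route at monoketal 12: the same conjugate addition is quenched with TMSOTf and the trimethylsilyl dienol ether of (5R)-2,3,4,4-tetramethoxy-5-methylcyclohex-2-en-1-one F3 is isolated. MeLi in THF at 0 °C should regenerate a copper-free and zinc-free lithium enolate, which is alkylated with bromide 10 in THF/HMPA at −78 to 0 °C, returning to the route at ketone 14.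

3. Step 5. The transient β,γ-unsaturated aldehyde may isomerise into conjugation under the basic conditions at 100 °C before it is allylated, or the level or sense of enantioselection may be insufficient. Fallback, leaving the route at alcohol 6: oxidation with 1,1,1-triacetoxy-1,1-dihydro-1,2-benziodoxol-3(1H)-one (DMP) and NaHCO3 in CH2Cl2 at 0 °C should give (3E,7E)-9-[(tert-butyldimethylsilyl)oxy]-3,7-dimethylnona-3,7-dienal F4, used at once. Allylboration with (−)-Ipc2B(allyl) (from (−)-Ipc2BOMe and allylMgBr) in Et2O at −78 °C, with NaOH/H2O2 work-up, should attack the Si face of the aldehyde and return to the route at alcohol 7.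

Further compounds
F1 | step 7 | (4S,6E,10E)-12-[(tert-butyldimethylsilyl)oxy]-6,10-dimethyldodeca-6,10-diene-1,4-diol | CC(C)(C)[Si](C)(C)OC/C=C(\C)CC/C=C(\C)C[C@@H](O)CCCO
F2 | step 7 | (5S)-5-{(2E,6E)-8-[(tert-butyldimethylsilyl)oxy]-2,6-dimethylocta-2,6-dien-1-yl}oxolan-2-one | CC(C)(C)[Si](C)(C)OC/C=C(\C)CC/C=C(\C)C[C@@H]1CCC(=O)O1
F3 | step 10 | trimethylsilyl dienol ether of (5R)-2,3,4,4-tetramethoxy-5-methylcyclohex-2-en-1-one | COC1=C(OC)C(O[Si](C)(C)C)=C[C@@H](C)C1(OC)OC
F4 | step 5 | (3E,7E)-9-[(tert-butyldimethylsilyl)oxy]-3,7-dimethylnona-3,7-dienal | CC(C)(C)[Si](C)(C)OC/C=C(\C)CC/C=C(\C)CC=O
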